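## The problem

Monochlorosulochrin (17) is a benzophenone with no ring fusion and no stereocentre, so the whole difficulty is constitutional. Its ketone carbon sits between four ortho substituents: the ester at C1 and the methoxy group at C3 of ring A, and the hydroxyls at C2' and C6' of ring B. The two bonds to that carbon are therefore the most crowded in the molecule. Ring A is a phloroglucinol-type ring whose oxygens must end up differentiated (C3–OMe, C5–OH) and which carries two adjacent carbon substituents at different oxidation levels (carboxyl at C1, ketone at C2). Ring B is an orcinol nucleus that must be substituted between its two oxygens and chlorinated once, at C3'. Because the target is achiral, a stereocentre that appears on the way (a benzhydrol carbon) needs no control as long as it is oxidised later. Reagent choice is limited by the methyl ester beside free phenols (saponification, lactonisation), the aryl chloride (hydrogenolysis, halogen–metal exchange), the C3 methyl ether ortho to the ketone (chelation-assisted cleavage by boron or aluminium halides) and the electron-rich rings (electrophilic oxidants). The feature that opens the molecule is the vicinal pair C1/C2 of ring A beside the C3 oxygen: this is the pattern a 3-alkoxyaryne produces when it takes a carbon nucleophile at C1 and a carbon electrophile at C2.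

## Retrosynthesis

**17 from 16.** The three phenolic O–H bonds are traced to three O–CH2OCH3 bonds in 16. Methoxymethyl ethers are preferred to an isopropyl or benzyl ether on ring A because one protic step in methanol removes all three. That step does not touch the methyl ester, the aryl chloride or the methyl ether ortho to the ketone, which BCl3 or hydrogenolysis could each endanger. The forward reaction only has to be an acetal exchange.

**16 from 15 from 13.** The ester O–CH3 bond is cut to give keto acid 15. The ketone of 15 is then taken back one oxidation level and tied to the carboxyl group as the lactone of 3-arylphthalide 13 (opened in the flask to carboxylate 14). The phthalide holds the C1 carbon at its final oxidation level and the C2 carbon one step below it, and it avoids any acylation at a position flanked on both sides. The forward steps are lactone opening, oxidation of a secondary benzhydrol and carboxylate alkylation.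

**13 from 12.** The lactone C=O is traced to the C=N–tBu group of cyclic imidate 12. This is a pure functional-group change; the forward reaction must hydrolyse the imidate on the nitrogen side without cleaving the acetals.

**12 from 4, 9 and 10.** Three bonds of the oxygen heterocycle are cut at once: aryl C7a–C1 (imidate carbon), aryl C3a–C3 (carbinol carbon) and O2–C1. This leads to aryne 11 (released from silyl triflate 4), aldehyde 9 and tert-butyl isocyanide (10).
- Against a Friedel–Crafts aroylation, this cut does not need an electrophile to enter a deactivated, doubly flanked position.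
- Against ortho-metalation of a ring A benzoate or benzamide, it avoids a choice between several oxygen-activated sites.
- The 26-carbon imidate falls into three components of at most three steps each.
- The forward reaction needs isocyanide attack at C1 of 11 only, capture of a hindered aldehyde by the aryl anion, and acetals that ignore fluoride.

**4 from 3 from 1.** The O–CH2OCH3 bond and then the C5–O bond are cut, via boronate 2, back to the catalogue 3-methoxyaryne precursor 1. Directed ortho-silylation of a differentially protected phloroglucinol monocarbamate was weighed for this fragment. It would have to choose between two doubly activated ortho positions, and the wrong choice gives an aryne with the two ring A oxygens interchanged. Introducing the C5 oxygen last avoids the question: in 1 only C5–H has no ortho neighbour, so sterically governed C–H borylation can go nowhere else.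

**9 from 7 from 6 from 5.** The formyl C–C bond (via aryllithium 8), the C–Cl bond and the two O–CH2OCH3 bonds are cut back to orcinol (5). Chlorinating bis-ether 6 rather than the free diphenol lets the two acetal groups shield the position between them. The same groups then direct lithiation to exactly that position.

## Roads not taken

**Alternative 1: Baeyer–Villiger cleavage of an anthraquinone.**
- Cut: the ester C–O bond and the C6'–O bond of ring B are traced to seven-membered lactone A2, a dibenzo[b,e]oxepine-6,11-dione pivalate, and that to the C10 carbonyl of anthraquinone A1.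
- Forward key step: CF3CO3H adds to the C10 carbonyl of A1, the one without peri oxygens, and the ring B carbon migrates to oxygen to give A2. Methanolysis of the lactone and loss of the pivalate would then give 17.
- Merits: it follows the biosynthesis. The full carbon skeleton, the chlorine, the methyl group and the C3 methyl ether are in place before the key step. Lactone opening delivers ester and phenol together with no oxidation-level adjustment. If it worked it would be shorter than the ten steps proposed here.
- Weak points: anthraquinone carbonyls are doubly conjugated and are poor acceptors for peracids. The two candidate migrating carbons differ little: the ring B carbon is para to chlorine and meta to the hydroxyl, the ring A carbon is meta to both of its oxygens. A pivalate offers only a weak bias, and the wrong migration gives the isomeric lactone and finally a ring B ester. A peracid would also meet a free phenolic ring. A1 itself needs a site-selective O-methylation, a site-selective chlorination and a selective acylation of a trioxygenated methylanthraquinone.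
- Comparison: this road is better in step count and in atom and redox economy. The chosen plan sets against that a regiochemistry fixed by a strong and well-understood substituent effect and precedent for each bond-forming step, where A1 to A2 depends on a migratory preference the structure does not provide.

**Alternative 2: ring A by aldol closure of a tetraketo ester.**
- Cut: the C1–C2 bond of ring A, and with it the aromatic ring, is opened to the acyclic methyl 8-aryl-2,4,6,8-tetraoxooctanoate A3.
- Forward key step: the methylene between the two carbonyls nearest the aryl ketone attacks the alpha-keto ester carbonyl. Dehydration and enolisation aromatise to methyl 2-aroyl-3,5-dihydroxybenzoate A4.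
- Merits: the ketone carbon is attached to ring B before ring A exists, so no crowded diaryl ketone has to be forged. The ester and aroyl groups come out vicinal automatically.
- Weak points: A3 is a beta-polycarbonyl chain with several enolisable methylenes and several carbonyl acceptors. Closure in the other direction, onto the aryl ketone, and pyrone formation compete. Building A3 needs polyanion acylation with a hindered ring B acyl donor. A4 has both ring A oxygens free, and the one to be methylated (C3, chelated to the ketone) is the less reactive; a protect–methylate–deprotect sequence on ring A would be needed.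
- Comparison: no part of this road is clearly shorter or safer than the chosen plan, which carries the C3/C5 differentiation from its first step and forms ring A bonds on an existing arene.

**Alternative 3: ring A by Diels–Alder reaction of an aroylpropiolate.**
- Cut: the ring A bonds C2–C3 and C1–C6 are opened to methyl 4-aryl-4-oxobut-2-ynoate A5 and 1,1-dimethoxy-3-(trimethylsilyloxy)buta-1,3-diene A6.
- Forward key step: cycloaddition, loss of methanol and desilylation give methyl 2-aroyl-5-hydroxy-3-methoxybenzoate A7. One acetal cleavage would then give 17.
- Merits: A5 is two steps from aldehyde 9 (alkynylation, oxidation), so this road reaches 17 in about seven steps plus the diene. The ester, the ketone, the C3 methyl ether and the free C5 hydroxyl appear at their final oxidation levels in one step. In step count and redox economy it is better than the chosen plan.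
- Weak points: the orientation depends on the ketone outweighing the ester as the directing acceptor on the same alkyne. The reversed orientation gives a constitutional isomer that is hard to separate. A6 is a very reactive ketene acetal that can also add in Michael or aldol fashion without closing the ring, and it is sensitive to hydrolysis. A5 is a doubly activated alkyne prone to polymerisation.
- Comparison: the chosen plan accepts three more steps and a detour through the carbinol oxidation level. In return its regiochemistry is set by the polarisation of a 3-alkoxyaryne, not by a contest between two acceptors, and both crowded carbons are installed from stable, separately purified components.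

Key step: step 6

Assumption: compound 1 is bought as a catalogue aryne precursor, orcinol (5) is used anhydrous, and the C=N geometry of 12 is left unassigned because it is lost in step 7.

## Route

Step 1
Reactants: 1 3-methoxy-2-(trimethylsilyl)phenyl trifluoromethanesulfonate
Product: 3 5-hydroxy-3-methoxy-2-(trimethylsilyl)phenyl trifluoromethanesulfonate, via pinacol boronate 2 (not isolated)
Conditions: [Ir(OMe)(cod)]2 (cat.), 4,4'-di-tert-butyl-2,2'-bipyridine (cat.), B2pin2, methyl tert-butyl ether, 60 °C; then NaBO3·4H2O, THF/H2O, rt
Reagents that add atoms: bis(pinacolato)diboron, CC1(C)OB(OC1(C)C)B1OC(C)(C)C(C)(C)O1 (boron of 2 only); sodium perborate tetrahydrate, O.O.O.O.[Na+].[O-]OB=O (the phenol oxygen)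
Why: C–H borylation under [Ir(OMe)(cod)]2/bipyridine catalysis is sterically governed and is known for 3-substituted 2-silylaryl triflates; C5–H is the only C–H of 1 without an ortho substituent. Perborate oxidation of the aryl boronate proceeds with retention at carbon and is mild enough to leave the Ar–OTf and Ar–SiMe3 groups in place.

Step 2
Reactants: 3 5-hydroxy-3-methoxy-2-(trimethylsilyl)phenyl trifluoromethanesulfonate
Product: 4 3-methoxy-5-(methoxymethoxy)-2-(trimethylsilyl)phenyl trifluoromethanesulfonate
Conditions: MOMCl, iPr2NEt, CH2Cl2, 0 °C to rt
Reagents that add atoms: chloromethyl methyl ether, COCCl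
Why: O-alkylation of a phenol with an alpha-chloro ether under amine base; no fluoride or strong acid is present, so the silyl triflate pair survives, and the resulting acetal is inert to fluoride in step 6.

Step 3
Reactants: 5 orcinol (5-methylbenzene-1,3-diol)
Product: 6 1,3-bis(methoxymethoxy)-5-methylbenzene
Conditions: MOMCl, iPr2NEt, CH2Cl2, 0 °C to rt
Reagents that add atoms: chloromethyl methyl ether, COCCl
Why: Standard double O-alkylation of a resorcinol with an alpha-chloro ether; the acetals later serve as ortho-directing groups and are removed together at the end.

Step 4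
Reactants: 6 1,3-bis(methoxymethoxy)-5-methylbenzene
Product: 7 2-chloro-1,5-bis(methoxymethoxy)-3-methylbenzene
Conditions: NCS (1.0 equiv), MeCN, 0 to 40 °C
Reagents that add atoms: N-chlorosuccinimide, O=C1CCC(=O)N1Cl
Why: Electrophilic aromatic chlorination of a resorcinol diether goes ortho/para to the two oxygens at the position beside the methyl group (two equivalent sites), while the position between the two acetal groups is shielded. The by-product is neutral succinimide, so the acetals are not exposed to HCl.

Step 5
Reactants: 7 2-chloro-1,5-bis(methoxymethoxy)-3-methylbenzene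
Product: 9 3-chloro-2,6-bis(methoxymethoxy)-4-methylbenzaldehyde, via aryllithium 8 (not isolated)
Conditions: n-BuLi, TMEDA, THF, −20 °C; DMF, −20 °C to rt; aq. NH4Cl
Reagents that add atoms: n-butyllithium, [Li]CCCC (lithium of 8 only); N,N-dimethylformamide, CN(C)C=O
Why: Directed ortho-metalation at the C–H flanked by two methoxymethoxy groups, followed by formylation with DMF. The chlorine has no ortho hydrogen, so no aryne can form, and Li–Cl exchange is slow at this temperature.

Step 6
Reactants: 4 3-methoxy-5-(methoxymethoxy)-2-(trimethylsilyl)phenyl trifluoromethanesulfonate; 9 3-chloro-2,6-bis(methoxymethoxy)-4-methylbenzaldehyde; 10 tert-butyl isocyanide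
Product: 12 racemic N-tert-butyl-3-[3-chloro-2,6-bis(methoxymethoxy)-4-methylphenyl]-4-methoxy-6-(methoxymethoxy)-3H-isobenzofuran-1-imine, via aryne 11 (not isolated)
Conditions: KF, 18-crown-6, THF, 0 °C to rt
Reagents that add atoms: none
Why: Fluoride attacks silicon of 4 and expels triflate to give aryne 11; the terminal carbon of isocyanide 10 adds to C1, the aryne carbon remote from the methoxy group, so that negative charge develops at C2 where the adjacent C3–O bond stabilises it inductively. The nitrilium/aryl-anion zwitterion then adds through C2 to the formyl carbon of 9, and the resulting alkoxide closes the oxygen heterocycle by 5-exo-dig attack on the nitrilium carbon. Three bonds (C1–C imidate, C2–C carbinol, O–C imidate) and one ring are thus formed in one operation. The closest known reaction type is the three-component coupling of arynes, isocyanides and aldehydes to N-alkyliminoisobenzofurans under KF/18-crown-6, applied here to a dialkoxyaryne and an ortho,ortho-disubstituted benzaldehyde. The single new stereocentre (C3 of the isobenzofuran) arises without any controlling element and 12 is racemic, which is accepted because step 8 turns this carbon into the ketone. The selectivity the step needs is the site of isocyanide attack on 11; it is secured by the C3 methoxy group through inductive polarisation and distortion of the aryne, while the C5 acetal oxygen, meta to C1 and para to C2, has little influence. Slow release of 11 at 0 °C in the presence of both partners keeps the aryne concentration low and favours capture by the isocyanide, the strongest nucleophile present, and the acetals, the aryl chloride and the aryl methyl group are inert to fluoride.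

Step 7
Reactants: 12 racemic N-tert-butyl-3-[3-chloro-2,6-bis(methoxymethoxy)-4-methylphenyl]-4-methoxy-6-(methoxymethoxy)-3H-isobenzofuran-1-imine
Product: 13 racemic 3-[3-chloro-2,6-bis(methoxymethoxy)-4-methylphenyl]-4-methoxy-6-(methoxymethoxy)-3H-isobenzofuran-1-one
Conditions: 0.5 M aq. citric acid, THF, rt
Reagents that add atoms: water, O
Why: Acid hydrolysis of a cyclic imidate: N-protonation, addition of water and expulsion of the amine from the protonated tetrahedral intermediate give the lactone. A weak acid at room temperature does not cleave aryl methoxymethyl ethers.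

Step 8
Reactants: 13 racemic 3-[3-chloro-2,6-bis(methoxymethoxy)-4-methylphenyl]-4-methoxy-6-(methoxymethoxy)-3H-isobenzofuran-1-one
Product: 15 2-[3-chloro-2,6-bis(methoxymethoxy)-4-methylbenzoyl]-3-methoxy-5-(methoxymethoxy)benzoic acid, via sodium hydroxy carboxylate 14 (not isolated)
Conditions: 2 M aq. NaOH, t-BuOH, 60 °C; then KMnO4, 0 °C to rt; filtration; cold 1 M HCl to pH 3
Reagents that add atoms: sodium hydroxide, [Na+].[OH-]
Why: Saponification opens the phthalide, and alkaline KMnO4 oxidises the secondary benzhydrol of the carboxylate to the diaryl ketone, the classical conversion of 3-arylphthalides into 2-aroylbenzoic acids; the stereocentre is erased here. The acid may rest as its lactol ring tautomer, which does not matter for step 9.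

Step 9
Reactants: 15 2-[3-chloro-2,6-bis(methoxymethoxy)-4-methylbenzoyl]-3-methoxy-5-(methoxymethoxy)benzoic acid
Product: 16 methyl 2-[3-chloro-2,6-bis(methoxymethoxy)-4-methylbenzoyl]-3-methoxy-5-(methoxymethoxy)benzoate
Conditions: MeI, K2CO3, DMF, rt
Reagents that add atoms: iodomethane, CI
Why: SN2 alkylation of the open-chain keto carboxylate gives the normal methyl ester and not the pseudo ester; all three phenols are masked, so only the carboxylate is methylated.

Step 10
Reactants: 16 methyl 2-[3-chloro-2,6-bis(methoxymethoxy)-4-methylbenzoyl]-3-methoxy-5-(methoxymethoxy)benzoate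
Product: 17 monochlorosulochrin (methyl 2-(3-chloro-2,6-dihydroxy-4-methylbenzoyl)-5-hydroxy-3-methoxybenzoate)
Conditions: 3 M HCl in MeOH, 40 °C
Reagents that add atoms: none
Why: Acid-catalysed acetal exchange transfers the three methoxymethyl groups to methanol; methanol as solvent makes ester exchange degenerate, and the aryl methyl ether, the aryl chloride and the ketone are inert under these conditions.

## Compound list

1 | 3-methoxy-2-(trimethylsilyl)phenyl trifluoromethanesulfonate | COc1cccc(OS(=O)(=O)C(F)(F)F)c1[Si](C)(C)C | starting material
2 | 3-methoxy-5-(4,4,5,5-tetramethyl-1,3,2-dioxaborolan-2-yl)-2-(trimethylsilyl)phenyl trifluoromethanesulfonate | COc1cc(B2OC(C)(C)C(C)(C)O2)cc(OS(=O)(=O)C(F)(F)F)c1[Si](C)(C)C | intermediate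
3 | 5-hydroxy-3-methoxy-2-(trimethylsilyl)phenyl trifluoromethanesulfonate | COc1cc(O)cc(OS(=O)(=O)C(F)(F)F)c1[Si](C)(C)C | intermediate
4 | 3-methoxy-5-(methoxymethoxy)-2-(trimethylsilyl)phenyl trifluoromethanesulfonate | COCOc1cc(OC)c([Si](C)(C)C)c(OS(=O)(=O)C(F)(F)F)c1 | intermediate
5 | orcinol (5-methylbenzene-1,3-diol) | Cc1cc(O)cc(O)c1 | starting material
6 | 1,3-bis(methoxymethoxy)-5-methylbenzene | COCOc1cc(C)cc(OCOC)c1 | intermediate
7 | 2-chloro-1,5-bis(methoxymethoxy)-3-methylbenzene | COCOc1cc(C)c(Cl)c(OCOC)c1 | intermediate
8 | [3-chloro-2,6-bis(methoxymethoxy)-4-methylphenyl]lithium | [Li]c1c(OCOC)cc(C)c(Cl)c1OCOC | intermediate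
9 | 3-chloro-2,6-bis(methoxymethoxy)-4-methylbenzaldehyde | COCOc1cc(C)c(Cl)c(OCOC)c1C=O | intermediate
10 | tert-butyl isocyanide | CC(C)(C)[N+]#[C-] | starting material
11 | 3-methoxy-5-(methoxymethoxy)benzyne | COC1=CC(OCOC)=CC#C1 | intermediate
12 | racemic N-tert-butyl-3-[3-chloro-2,6-bis(methoxymethoxy)-4-methylphenyl]-4-methoxy-6-(methoxymethoxy)-3H-isobenzofuran-1-imine | CC(C)(C)N=C1OC(c2c(OCOC)cc(C)c(Cl)c2OCOC)c2c(OC)cc(OCOC)cc21 | intermediate
13 | racemic 3-[3-chloro-2,6-bis(methoxymethoxy)-4-methylphenyl]-4-methoxy-6-(methoxymethoxy)-3H-isobenzofuran-1-one | O=C1OC(c2c(OCOC)cc(C)c(Cl)c2OCOC)c2c(OC)cc(OCOC)cc21 | intermediate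
14 | racemic sodium 2-{[3-chloro-2,6-bis(methoxymethoxy)-4-methylphenyl](hydroxy)methyl}-3-methoxy-5-(methoxymethoxy)benzoate | [Na+].[O-]C(=O)c1cc(OCOC)cc(OC)c1C(O)c1c(OCOC)cc(C)c(Cl)c1OCOC | intermediate
15 | 2-[3-chloro-2,6-bis(methoxymethoxy)-4-methylbenzoyl]-3-methoxy-5-(methoxymethoxy)benzoic acid | OC(=O)c1cc(OCOC)cc(OC)c1C(=O)c1c(OCOC)cc(C)c(Cl)c1OCOC | intermediate
16 | methyl 2-[3-chloro-2,6-bis(methoxymethoxy)-4-methylbenzoyl]-3-methoxy-5-(methoxymethoxy)benzoate | COC(=O)c1cc(OCOC)cc(OC)c1C(=O)c1c(OCOC)cc(C)c(Cl)c1OCOC | intermediate
17 | monochlorosulochrin, methyl 2-(3-chloro-2,6-dihydroxy-4-methylbenzoyl)-5-hydroxy-3-methoxybenzoate | COC(=O)c1cc(O)cc(OC)c1C(=O)c1c(O)cc(C)c(Cl)c1O | target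

## Step count and risks

Total step count: 10. Longest linear sequence: 8 steps (steps 3 to 10, from orcinol 5); the aryne branch (steps 1 and 2) joins at step 6.

**Step 6 (key step).** The aryl anion of the nitrilium zwitterion may be consumed by proton transfer or by addition to a second aryne faster than it adds to the shielded, electron-rich formyl group of 9, so that two-component products dominate. The fallback forms the same two carbon–carbon bonds stepwise with a persistent nucleophile. It sets out from 4 and returns at 13. Aryne 11 is released from 4 with CsF in the presence of I2 to give 1,2-diiodo-3-methoxy-5-(methoxymethoxy)benzene F1. Exchange with iPrMgCl·LiCl at −40 °C takes place at the iodine beside the methoxy group and gives [2-iodo-6-methoxy-4-(methoxymethoxy)phenyl]magnesium chloride F2. Addition of F2 to 9 gives racemic [3-chloro-2,6-bis(methoxymethoxy)-4-methylphenyl][2-iodo-6-methoxy-4-(methoxymethoxy)phenyl]methanol F3. Carbonylative lactonisation of F3 (Pd(OAc)2, 1,1'-bis(diphenylphosphino)ferrocene, CO, K2CO3, DMF) closes the phthalide 13.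

**Step 8.** Hydride abstraction from the shielded benzhydrol C–H may be slow, so that the hydroxy acid relactonises on acidification; forcing the oxidation risks attack on the ring B methyl group. The fallback avoids the oxidant and sets out from 13, returning at 16. Deprotonation of 13 at C3 with LiN(SiMe3)2 in THF at −78 °C gives lithium 3-[3-chloro-2,6-bis(methoxymethoxy)-4-methylphenyl]-4-methoxy-6-(methoxymethoxy)isobenzofuran-1-olate F4. Hydroxylation of F4 with 2-(phenylsulfonyl)-3-phenyloxaziridine gives racemic 3-[3-chloro-2,6-bis(methoxymethoxy)-4-methylphenyl]-3-hydroxy-4-methoxy-6-(methoxymethoxy)-3H-isobenzofuran-1-one F5, the ring tautomer of 15. F5 opens under MeI/K2CO3 in DMF and is methylated to 16.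

**Step 1.** The silyl triflate pair may be lost in the basic oxidative stage (attack of hydroxide or peroxide at silicon or sulfur), or borylation may partly occur beside the methoxy group. The fallback moves the oxygenation to a stage that carries neither group. It sets out from 1 and returns at 13.
- Compound 1 is used directly in the three-component coupling with 9 and 10 (KF, 18-crown-6, THF). Through 3-methoxybenzyne F6 this gives racemic N-tert-butyl-3-[3-chloro-2,6-bis(methoxymethoxy)-4-methylphenyl]-4-methoxy-3H-isobenzofuran-1-imine F7.
- Hydrolysis with aq. citric acid gives racemic 3-[3-chloro-2,6-bis(methoxymethoxy)-4-methylphenyl]-4-methoxy-3H-isobenzofuran-1-one F8.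
- Borylation with B2pin2 under [Ir(OMe)(cod)]2/4,4'-di-tert-butyl-2,2'-bipyridine goes to C6, the only unhindered C–H, and gives racemic 3-[3-chloro-2,6-bis(methoxymethoxy)-4-methylphenyl]-4-methoxy-6-(4,4,5,5-tetramethyl-1,3,2-dioxaborolan-2-yl)-3H-isobenzofuran-1-one F9.
- NaBO3·4H2O oxidation gives racemic 3-[3-chloro-2,6-bis(methoxymethoxy)-4-methylphenyl]-6-hydroxy-4-methoxy-3H-isobenzofuran-1-one F10.
- MOMCl/iPr2NEt converts F10 into 13.

**Step 4.** A second chlorination, attack at the position between the two acetal groups, or acetal loss through adventitious acid may erode the yield of 7. The fallback reverses the order of formylation and chlorination and sets out from 6, returning at 9. Lithiation of 6 (n-BuLi, TMEDA, THF) gives [2,6-bis(methoxymethoxy)-4-methylphenyl]lithium F11. Formylation of F11 with DMF gives 2,6-bis(methoxymethoxy)-4-methylbenzaldehyde F12. The two open ring positions of F12 are equivalent and the formyl group damps a second substitution, so chlorination with NCS in DMF gives 9.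

## Further compounds

F1 | step 6 | 1,2-diiodo-3-methoxy-5-(methoxymethoxy)benzene | COCOc1cc(I)c(I)c(OC)c1
F2 | step 6 | [2-iodo-6-methoxy-4-(methoxymethoxy)phenyl]magnesium chloride | COCOc1cc(I)c([Mg]Cl)c(OC)c1
F3 | step 6 | racemic [3-chloro-2,6-bis(methoxymethoxy)-4-methylphenyl][2-iodo-6-methoxy-4-(methoxymethoxy)phenyl]methanol | COCOc1cc(I)c(C(O)c2c(OCOC)cc(C)c(Cl)c2OCOC)c(OC)c1
F4 | step 8 | lithium 3-[3-chloro-2,6-bis(methoxymethoxy)-4-methylphenyl]-4-methoxy-6-(methoxymethoxy)isobenzofuran-1-olate | [Li+].[O-]C1=C2C=C(OCOC)C=C(OC)C2=C(O1)c1c(OCOC)cc(C)c(Cl)c1OCOC
F5 | step 8 | racemic 3-[3-chloro-2,6-bis(methoxymethoxy)-4-methylphenyl]-3-hydroxy-4-methoxy-6-(methoxymethoxy)-3H-isobenzofuran-1-one | O=C1OC(O)(c2c(OCOC)cc(C)c(Cl)c2OCOC)c2c(OC)cc(OCOC)cc21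
F6 | step 1 | 3-methoxybenzyne | COC1=CC=CC#C1
F7 | step 1 | racemic N-tert-butyl-3-[3-chloro-2,6-bis(methoxymethoxy)-4-methylphenyl]-4-methoxy-3H-isobenzofuran-1-imine | CC(C)(C)N=C1OC(c2c(OCOC)cc(C)c(Cl)c2OCOC)c2c(OC)cccc21
F8 | step 1 | racemic 3-[3-chloro-2,6-bis(methoxymethoxy)-4-methylphenyl]-4-methoxy-3H-isobenzofuran-1-one | O=C1OC(c2c(OCOC)cc(C)c(Cl)c2OCOC)c2c(OC)cccc21
F9 | step 1 | racemic 3-[3-chloro-2,6-bis(methoxymethoxy)-4-methylphenyl]-4-methoxy-6-(4,4,5,5-tetramethyl-1,3,2-dioxaborolan-2-yl)-3H-isobenzofuran-1-one | O=C1OC(c2c(OCOC)cc(C)c(Cl)c2OCOC)c2c(OC)cc(B3OC(C)(C)C(C)(C)O3)cc21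
F10 | step 1 | racemic 3-[3-chloro-2,6-bis(methoxymethoxy)-4-methylphenyl]-6-hydroxy-4-methoxy-3H-isobenzofuran-1-one | O=C1OC(c2c(OCOC)cc(C)c(Cl)c2OCOC)c2c(OC)cc(O)cc21
F11 | step 4 | [2,6-bis(methoxymethoxy)-4-methylphenyl]lithium | [Li]c1c(OCOC)cc(C)cc1OCOC
F12 | step 4 | 2,6-bis(methoxymethoxy)-4-methylbenzaldehyde | COCOc1cc(C)cc(OCOC)c1C=O
A1 | alternative 1 | 2-chloro-1-hydroxy-8-methoxy-3-methyl-9,10-dioxo-9,10-dihydroanthracen-6-yl pivalate | Cc1cc2C(=O)c3cc(OC(=O)C(C)(C)C)cc(OC)c3C(=O)c2c(O)c1Cl
A2 | alternative 1 | chlorinated dibenzo[b,e]oxepine-6,11-dione lactone pivalate | Cc1cc2OC(=O)c3cc(OC(=O)C(C)(C)C)cc(OC)c3C(=O)c2c(O)c1Cl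
A3 | alternative 2 | methyl 8-[3-chloro-2,6-bis(methoxymethoxy)-4-methylphenyl]-2,4,6,8-tetraoxooctanoate | COC(=O)C(=O)CC(=O)CC(=O)CC(=O)c1c(OCOC)cc(C)c(Cl)c1OCOC
A4 | alternative 2 | methyl 2-[3-chloro-2,6-bis(methoxymethoxy)-4-methylbenzoyl]-3,5-dihydroxybenzoate | COC(=O)c1cc(O)cc(O)c1C(=O)c1c(OCOC)cc(C)c(Cl)c1OCOC
A5 | alternative 3 | methyl 4-[3-chloro-2,6-bis(methoxymethoxy)-4-methylphenyl]-4-oxobut-2-ynoate | COC(=O)C#CC(=O)c1c(OCOC)cc(C)c(Cl)c1OCOC
A6 | alternative 3 | 1,1-dimethoxy-3-(trimethylsilyloxy)buta-1,3-diene | COC(OC)=CC(=C)O[Si](C)(C)C
A7 | alternative 3 | methyl 2-[3-chloro-2,6-bis(methoxymethoxy)-4-methylbenzoyl]-5-hydroxy-3-methoxybenzoate | COC(=O)c1cc(O)cc(OC)c1C(=O)c1c(OCOC)cc(C)c(Cl)c1OCOC
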